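Assumption: the target is taken as the aryl hydrogen sulfate exactly as drawn; since aryl sulfate monoesters are robust only as salts, 18 and 19 are written as the acids but should be carried and stored as their triethylammonium (or sodium) salts, the acid form being released only by brief contact with a cold acidic ion-exchange resin if it is wanted.

## Structural features

The target 19 is a flavonol: benzo ring A is fused through C4a–C8a to pyranone ring C, which carries the 4-hydroxyphenyl ring B on C2 and an enolic hydroxyl on C3. There is no stereocentre. Ring A bears oxygen on the three adjacent carbons C5, C6 and C7, leaving only C8 unsubstituted, and the C7 oxygen is esterified as a hydrogen sulfate. The sulfate monoester is the most fragile group (acid-catalysed solvolysis), the free 5,6-dihydroxy unit is easily oxidised to a quinone, and the C5 hydroxyl is hydrogen-bonded to the C4 carbonyl. The skeleton is simple; the difficulty is telling the oxygens apart. O7 alone must be sulfated beside O5, O6, O3 and O4', and ring C must close through O1, the oxygen whose neighbour is the unsubstituted C8, not through the C5 oxygen, which would give the isomeric 5,7,8-oxygenated flavone. The key step uses the fact that C4 is a single carbonyl carbon between C4a of ring A (flanked by the O1-bearing C8a and the oxygen-bearing C5) and the oxygen-bearing C3. C4 can therefore be supplied as carbon monoxide between an aryl iodide (C4a–I) and the alpha carbon of an alpha-alkoxy ketone that already holds C3, C2 and ring B. Because the tetraoxygenated phenol behind ring A is symmetric, its two ortho C–H positions are identical, so one iodination fixes C4a and thereby which oxygen is O1. In the iodide the silyl ether oxygen maps to O1, the two acetal oxygens to O5 and O7, and the benzyl ether oxygen to O6; this assignment was checked atom by atom against the target and needs no correction.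

## Logic of the disconnections

19 to 18: the three benzylic C–O bonds at O3, O6 and O4' are cut. Benzyl ethers are the only masks here that can be removed under neutral conditions once the sulfate is present, and they keep the oxidation-prone ring A covered until the last operation. The forward step must cleave three ethers without touching the O–S bond or the C2=C3 bond of ring C.

18 to 17: the O7–S bond is cut. In 17 only two hydroxyls are free, and one of them (O5) is held in a hydrogen bond to the C4 carbonyl, so the regiochemistry of sulfation rests on that difference and needs no further protecting group. The sulfating agent must be mild enough to leave the chelated hydroxyl alone.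

17 to 14: the O1–C2 bond of ring C is cut, C2 returns to a ketone, O5 and O7 are masked again as acetals and O1 as a silyl ether. Cyclodehydration of a 1-(2-hydroxyaryl)-1,3-diketone is the most reliable way to a flavone, and the cut turns the heterocycle into an open-chain 2-alkoxy-1,3-diketone. The forward sequence (through 15 and 16) must free and engage O1 before O5 is unveiled, which is why the two kinds of mask are orthogonal.

14 to 7, 12 and 13: the bonds C4a–C4 and C4–C3 are cut, so that C4 becomes 13. This gives two fragments of similar size, each with all its oxygens in place and at the final oxidation level. The forward step must insert 13 faster than the aryl group couples directly with the enolate, acylate the enolate at carbon, and accept an iodide with two ortho substituents.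

7 to 6 to 5: the O–Si bond and then the C–I bond are cut. 5 is symmetric, so only one mono-iodide can form and its hydroxyl is by necessity the neighbour of the iodinated carbon. The forward iodination must stop after one halogen.

5 to 3 (through 4), then 3 to 2 to 1: the phenolic C–O bond is traced back to a formyl group, the two acetal O–C bonds are cut, and finally the O4–benzyl bond. 1 is commercial and has the three contiguous oxygens in place; its 4-hydroxyl is the most acidic, which the forward mono-benzylation has to exploit.

12 to 9 and 10 (through 11), then 9 to 8: the aryl–carbonyl bond and the amide C–N bond are cut. Both building blocks are commercial; the forward addition must stop at the ketone.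

## Other disconnections considered

Alternative 1: The cut is O1–C2, with ring C formed as a 2H-chromene. Forward, the cinnamylhydroquinone A1 (2-{(2E)-3-[4-(benzyloxy)phenyl]prop-2-en-1-yl}-3,5-bis(prop-2-en-1-yloxy)benzene-1,4-diol) would be oxidised with Ag2O and warmed in pyridine; tautomerisation to a vinyl ortho-quinone methide stage and oxa-six-electron electrocyclisation would give the racemic chromenol A2.
- In its favour: the closure is pericyclic and needs no catalyst, no carbon monoxide and no aryl halide. O1 is defined by the quinone carbonyl next to the cinnamyl chain, so on the question of which oxygen closes the ring it is the equal of the chosen plan, and on operational simplicity of the ring-forming event it is the better.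
- Against it: A2 has the wrong oxidation pattern everywhere in ring C. C4 is an alkene CH, C3 carries no oxygen, and C2 is an sp3 stereocentre that must later be erased. At least three redox operations would follow, and any epoxidation or dihydroxylation of C3=C4 would have to compete with the two allyl ethers. The hydroxyl that A2 leaves free is O6, whereas the target needs O7 singled out, so the protecting groups would have to be reshuffled.
- Comparison: on structure the chosen plan delivers C4 as a carbonyl and C3 with its oxygen in the bond-forming step. On mechanism the alternative is the cleaner single event. On step economy the chosen plan is clearly shorter after the key step (three steps against an estimated six or more).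

Alternative 2: The cut is C4–C4a. Forward, the symmetric phenol 5 would add to the ynal A3 (3-[4-(benzyloxy)phenyl]prop-2-ynal) to give the Z enal A4 ((2Z)-3-[4-(benzyloxy)-3,5-bis(methoxymethoxy)phenoxy]-3-[4-(benzyloxy)phenyl]prop-2-enal). tert-Butyl hydroperoxide with catalytic Bu4NBr at about 100 °C would then turn the formyl C–H into an acyl radical that attacks an ortho carbon of the aryloxy ring and, after oxidative rearomatisation, gives the flavone A5.
- In its favour: it starts from the same phenol 5 but needs neither iodination nor a silyl marker, because O1 is simply the oxygen that was arylated. On that point and on the step count up to the closed ring it is better than the chosen plan. Either ortho C–H gives the same product, so on regiochemical certainty at C4a it is equal.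
- Against it: A5 has no oxygen on C3. A late C3 hydroxylation of the flavone would be needed, and the new hydroxyl would then have to be protected or would compete in the sulfation, which removes the clean two-hydroxyl situation of 17. The oxygen-centred radicals of the key step can also abstract hydrogen from two benzylic ether CH2 groups and two acetal CH2 groups, and the carbon to be attacked is crowded by the adjacent acetal.
- Comparison: on structure the chosen plan carries the C3 oxygen from the start. On mechanism a two-electron acylpalladium pathway tolerates benzyl ethers and acetals better than a radical chain should. On step economy the early saving of the alternative is expected to be used up by the C3 oxygenation and its protection.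

Alternative 3: The cut is C3–C4. Forward, the dialdehyde A6 (racemic 3-(benzyloxy)-6-{1-[4-(benzyloxy)phenyl]-2-oxoethoxy}-2,4-bis(methoxymethoxy)benzaldehyde) would be treated with a triazolium salt and DBU; the carbene would convert the aromatic formyl group into an acyl anion equivalent that adds to the aliphatic one, giving the 3-hydroxychroman-4-one A7 as a racemic mixture of diastereomers.
- In its favour: one organocatalytic bond formation sets the C4 carbonyl and the C3 hydroxyl together, without carbon monoxide or palladium, which is a point on which it is better. ortho-Formylation of symmetric 5 is as unambiguous as the iodination of the chosen plan (equal), and O1 is fixed by O-alkylation, so no marker group is required (equal or better).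
- Against it: the two aldehydes are badly matched for the required sense of addition. The aromatic one is hindered by two ortho oxygens and electron-rich, the aliphatic one is unhindered, so the crossed benzoin could run the other way to the 4-hydroxychroman-3-one A8 (6-(benzyloxy)-2-[4-(benzyloxy)phenyl]-4-hydroxy-5,7-bis(methoxymethoxy)-2H-chromen-3(4H)-one). A6 is an alpha-aryloxy arylacetaldehyde, prone to enolisation, self-condensation and air oxidation, and would take several steps to make. A7 still needs dehydrogenation across C2–C3, and its free C3 hydroxyl again complicates the selective sulfation.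
- Comparison: on structure both plans reach the correct oxidation level at C3 and C4, the alternative with the hydroxyl free, the chosen plan with it benzylated, which suits the endgame better. On mechanism the chosen plan has no ambiguity of polarity between two like groups. On step economy the alternative is estimated to be longer, because of the dialdehyde synthesis and the extra oxidation.

Key step: step 8

## Route

Step 1
Reactants: 1 3,4,5-trihydroxybenzaldehyde
Product: 2 4-(benzyloxy)-3,5-dihydroxybenzaldehyde
Conditions: BnBr (1.0 equiv), NaHCO3, NaI (cat.), DMF, 40 °C
Reagents that add atoms: benzyl bromide, BrCc1ccccc1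
Why: Williamson etherification under weak base: only the 4-hydroxyl, para to the formyl group and therefore the most acidic, is ionised by NaHCO3, so one equivalent of benzyl bromide should alkylate O4 and leave the two flanking hydroxyls free.

Step 2
Reactants: 2 4-(benzyloxy)-3,5-dihydroxybenzaldehyde
Product: 3 4-(benzyloxy)-3,5-bis(methoxymethoxy)benzaldehyde
Conditions: MOMCl (3 equiv), K2CO3, acetone, 0 °C → rt
Reagents that add atoms: chloromethyl methyl ether, COCCl
Why: Standard O-alkylation of the two remaining, equivalent phenols gives the symmetric bis-acetal; the aldehyde and the benzyl ether are inert.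

Step 3
Reactants: 3 4-(benzyloxy)-3,5-bis(methoxymethoxy)benzaldehyde
Product: 5 4-(benzyloxy)-3,5-bis(methoxymethoxy)phenol, via aryl formate 4 (not isolated)
Conditions: mCPBA, CH2Cl2, 0 °C → rt; aq NaHCO3/Na2S2O3 wash; then K2CO3 (cat.), MeOH, rt
Reagents that add atoms: 3-chloroperoxybenzoic acid, O=C(OO)c1cccc(Cl)c1
Why: Dakin-type Baeyer–Villiger oxidation: the electron-rich aryl group migrates in the Criegee intermediate to give formate 4, which mild methanolysis cleaves to the symmetric phenol; acetals and benzyl ether tolerate both stages.

Step 4
Reactants: 5 4-(benzyloxy)-3,5-bis(methoxymethoxy)phenol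
Product: 6 4-(benzyloxy)-2-iodo-3,5-bis(methoxymethoxy)phenol
Conditions: NIS (1.0 equiv), DMF, −20 → 0 °C, dark
Reagents that add atoms: N-iodosuccinimide, O=C1CCC(=O)N1I
Why: Electrophilic aromatic iodination of a strongly activated phenol whose only two free positions are ortho to the hydroxyl and equivalent by symmetry, so only one mono-iodide can form. One equivalent of reagent at low temperature, together with the crowding and deactivation caused by the first iodine, should stop the reaction there.

Step 5
Reactants: 6 4-(benzyloxy)-2-iodo-3,5-bis(methoxymethoxy)phenol
Product: 7 tert-butyl[4-(benzyloxy)-2-iodo-3,5-bis(methoxymethoxy)phenoxy]dimethylsilane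
Conditions: TBSCl, imidazole, DMF, rt
Reagents that add atoms: tert-butyldimethylsilyl chloride, CC(C)(C)[Si](C)(C)Cl
Why: Routine imidazole-promoted silylation of the phenol; the silyl ether marks this oxygen as the future O1 and is orthogonal to the acetals and the benzyl ether.

Step 6
Reactants: 8 (benzyloxy)acetyl chloride
Product: 9 2-(benzyloxy)-N-methoxy-N-methylacetamide
Conditions: MeNH(OMe)·HCl, K2CO3, H2O/CH2Cl2, 0 °C → rt
Reagents that add atoms: N,O-dimethylhydroxylamine hydrochloride, CNOC.Cl
Why: Schotten–Baumann acylation of the hydroxylamine gives the Weinreb amide.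

Step 7
Reactants: 10 1-(benzyloxy)-4-bromobenzene; 9 2-(benzyloxy)-N-methoxy-N-methylacetamide
Product: 12 2-(benzyloxy)-1-[4-(benzyloxy)phenyl]ethan-1-one, via arylmagnesium bromide 11 (not isolated)
Conditions: Mg turnings, I2 (cat.), THF, reflux; then 9, THF, 0 °C → rt; 1 M HCl (aq), 0 °C
Reagents that add atoms: none
Why: Grignard formation followed by Weinreb ketone synthesis: the five-membered magnesium chelate of the tetrahedral adduct prevents over-addition and collapses to the ketone only on acidic quench.

Step 8
Reactants: 7 tert-butyl[4-(benzyloxy)-2-iodo-3,5-bis(methoxymethoxy)phenoxy]dimethylsilane; 12 2-(benzyloxy)-1-[4-(benzyloxy)phenyl]ethan-1-one (2 equiv); 13 carbon monoxide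
Product: 14 2-(benzyloxy)-1-{3-(benzyloxy)-6-[(tert-butyldimethylsilyl)oxy]-2,4-bis(methoxymethoxy)phenyl}-3-[4-(benzyloxy)phenyl]propane-1,3-dione (enolisable)
Conditions: Pd(dba)2 (5 mol %), Xantphos (5 mol %), MgCl2 (2.5 equiv), Et3N (4 equiv), CO (1 atm), 1,4-dioxane, 80 °C; aq citric acid work-up
Reagents that add atoms: none
Why: Carbonylative alpha-arylation of a ketone, the known palladium-catalysed three-component route from aryl iodides, CO and ketone enolates to 1,3-diketones. Oxidative addition of the C4a–I bond of 7 to zerovalent palladium carrying Xantphos gives an arylpalladium iodide that takes up CO and undergoes migratory insertion to the aroylpalladium species, which creates C4a–C4. Soft enolisation of 12 by MgCl2/Et3N gives a magnesium enolate chelated through the alpha-benzyloxy oxygen; it replaces iodide on palladium and C–C reductive elimination forms C4–C3, after which the product is held as the magnesium chelate of its enolate until the acidic work-up. No ring is closed, and the only new sp3 centre (C2 of the propanedione, the future C3) is enolisable and raises no stereochemical issue. The step needs CO insertion to outrun direct alpha-arylation: the two ortho substituents (silyloxy and methoxymethoxy) crowd the arylpalladium and are relieved by insertion, CO is present throughout, and the wide bite angle of Xantphos favours reductive elimination from the acyl complex. It also needs C- rather than O-acylation, which the chelated, covalent magnesium enolate favours, and trapping of the diketone as its magnesium enolate guards it against a second acylation and retro-Claisen cleavage. The aryl silyl ether, the acetals and the benzyl ethers are inert to Et3N/MgCl2 at 80 °C, so O1 stays marked for step 9.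

Step 9
Reactants: 14 2-(benzyloxy)-1-{3-(benzyloxy)-6-[(tert-butyldimethylsilyl)oxy]-2,4-bis(methoxymethoxy)phenyl}-3-[4-(benzyloxy)phenyl]propane-1,3-dione
Product: 17 3,6-bis(benzyloxy)-2-[4-(benzyloxy)phenyl]-5,7-dihydroxy-4H-chromen-4-one, via ring C hemiketal 15 (not isolated), via bis-MOM flavone 16 (not isolated)
Conditions: Bu4NF (1.1 equiv), AcOH (1.1 equiv), THF, 0 °C; aqueous work-up; then HCl (1.25 M in MeOH), THF, rt → 50 °C
Reagents that add atoms: none
Why: Buffered fluoride cleaves only the aryl silyl ether; the freed O1 phenol adds to the C2 carbonyl (6-exo-trig) to give hemiketal 15, and acid dehydrates it to the aromatic pyranone 16, as in the last stage of a Baker–Venkataraman flavone synthesis, before the slower methanolysis of the two acetals releases O5 and O7. Because O5 is still an acetal when the ring closes, only the 5,6,7-oxygenated isomer can form; benzyl ethers are stable to methanolic HCl.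

Step 10
Reactants: 17 3,6-bis(benzyloxy)-2-[4-(benzyloxy)phenyl]-5,7-dihydroxy-4H-chromen-4-one
Product: 18 3,6-bis(benzyloxy)-2-[4-(benzyloxy)phenyl]-5-hydroxy-4-oxo-4H-chromen-7-yl hydrogen sulfate (handled as its triethylammonium salt)
Conditions: SO3·NMe3 (4 equiv), Et3N, DMF, 60 °C
Reagents that add atoms: sulfur trioxide–trimethylamine complex, C[N+](C)(C)S(=O)(=O)[O-]
Why: O-Sulfation of a phenol with an amine–sulfur trioxide complex: the 7-hydroxyl is acidic and free, whereas the 5-hydroxyl is locked in a hydrogen bond to the C4 carbonyl and characteristically resists these reagents, so monosulfation at O7 is expected.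

Step 11
Reactants: 18 3,6-bis(benzyloxy)-2-[4-(benzyloxy)phenyl]-5-hydroxy-4-oxo-4H-chromen-7-yl hydrogen sulfate
Product: 19 3,5,6-trihydroxy-2-(4-hydroxyphenyl)-4-oxo-4H-chromen-7-yl hydrogen sulfate (target)
Conditions: H2 (1 atm), Pd/C (10 wt % Pd), THF/MeOH, rt; filtration and concentration under argon
Reagents that add atoms: none
Why: Catalytic hydrogenolysis of the three benzyl ethers (two aryl, one enol) under neutral conditions; aryl sulfate salts are stable to these conditions and the ammonium counter-ion keeps the medium from turning acidic, and the pyranone double bond is not expected to be reduced at ambient pressure.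

## Compound list

1 | 3,4,5-trihydroxybenzaldehyde | O=Cc1cc(O)c(O)c(O)c1 | starting material
2 | 4-(benzyloxy)-3,5-dihydroxybenzaldehyde | O=Cc1cc(O)c(OCc2ccccc2)c(O)c1 | intermediate
3 | 4-(benzyloxy)-3,5-bis(methoxymethoxy)benzaldehyde | O=Cc1cc(OCOC)c(OCc2ccccc2)c(OCOC)c1 | intermediate
4 | 4-(benzyloxy)-3,5-bis(methoxymethoxy)phenyl formate (not isolated) | O=COc1cc(OCOC)c(OCc2ccccc2)c(OCOC)c1 | intermediate
5 | 4-(benzyloxy)-3,5-bis(methoxymethoxy)phenol | Oc1cc(OCOC)c(OCc2ccccc2)c(OCOC)c1 | intermediate
6 | 4-(benzyloxy)-2-iodo-3,5-bis(methoxymethoxy)phenol | Oc1cc(OCOC)c(OCc2ccccc2)c(OCOC)c1I | intermediate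
7 | tert-butyl[4-(benzyloxy)-2-iodo-3,5-bis(methoxymethoxy)phenoxy]dimethylsilane | CC(C)(C)[Si](C)(C)Oc1cc(OCOC)c(OCc2ccccc2)c(OCOC)c1I | intermediate
8 | (benzyloxy)acetyl chloride | O=C(Cl)COCc1ccccc1 | starting material
9 | 2-(benzyloxy)-N-methoxy-N-methylacetamide | CON(C)C(=O)COCc1ccccc1 | intermediate
10 | 1-(benzyloxy)-4-bromobenzene | Brc1ccc(OCc2ccccc2)cc1 | starting material
11 | [4-(benzyloxy)phenyl]magnesium bromide (not isolated) | Br[Mg]c1ccc(OCc2ccccc2)cc1 | intermediate
12 | 2-(benzyloxy)-1-[4-(benzyloxy)phenyl]ethan-1-one | O=C(COCc1ccccc1)c1ccc(OCc2ccccc2)cc1 | intermediate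
13 | carbon monoxide | [C-]#[O+] | starting material
14 | 2-(benzyloxy)-1-{3-(benzyloxy)-6-[(tert-butyldimethylsilyl)oxy]-2,4-bis(methoxymethoxy)phenyl}-3-[4-(benzyloxy)phenyl]propane-1,3-dione (racemic keto form in equilibrium with its enols) | CC(C)(C)[Si](C)(C)Oc1cc(OCOC)c(OCc2ccccc2)c(OCOC)c1C(=O)C(OCc1ccccc1)C(=O)c1ccc(OCc2ccccc2)cc1 | intermediate
15 | 3,6-bis(benzyloxy)-2-[4-(benzyloxy)phenyl]-2-hydroxy-5,7-bis(methoxymethoxy)-2,3-dihydro-4H-chromen-4-one (racemic, mixture of diastereomers, in equilibrium with the open-chain phenol; not isolated) | O=C1c2c(OCOC)c(OCc3ccccc3)c(OCOC)cc2OC(O)(c2ccc(OCc3ccccc3)cc2)C1OCc1ccccc1 | intermediate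
16 | 3,6-bis(benzyloxy)-2-[4-(benzyloxy)phenyl]-5,7-bis(methoxymethoxy)-4H-chromen-4-one (not isolated) | O=c1c(OCc2ccccc2)c(-c2ccc(OCc3ccccc3)cc2)oc2cc(OCOC)c(OCc3ccccc3)c(OCOC)c12 | intermediate
17 | 3,6-bis(benzyloxy)-2-[4-(benzyloxy)phenyl]-5,7-dihydroxy-4H-chromen-4-one | O=c1c(OCc2ccccc2)c(-c2ccc(OCc3ccccc3)cc2)oc2cc(O)c(OCc3ccccc3)c(O)c12 | intermediate
18 | 3,6-bis(benzyloxy)-2-[4-(benzyloxy)phenyl]-5-hydroxy-4-oxo-4H-chromen-7-yl hydrogen sulfate | O=c1c(OCc2ccccc2)c(-c2ccc(OCc3ccccc3)cc2)oc2cc(OS(=O)(=O)O)c(OCc3ccccc3)c(O)c12 | intermediate
19 | 3,5,6-trihydroxy-2-(4-hydroxyphenyl)-4-oxo-4H-chromen-7-yl hydrogen sulfate | O=c1c(O)c(-c2ccc(O)cc2)oc2cc(OS(=O)(=O)O)c(O)c(O)c12 | target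

## Step count and least certain steps

Total: 11 steps. Longest linear sequence: 9 steps (steps 1, 2, 3, 4, 5, 8, 9, 10, 11); the ketone branch (steps 6 and 7) joins at step 8.

Step 8 (key step). The most likely failure is sluggish oxidative addition and CO insertion at the iodide, which is electron-rich and substituted at both ortho positions. That would let reductive loss of iodine, deactivation of the catalyst under CO, or direct coupling of the aryl group with the enolate take over. Fallback, setting out from 7 and 9 and returning at 14: iodine–magnesium exchange of 7 with iPrMgCl·LiCl in THF at −20 °C and acylation of the arylmagnesium species by 9 would give the ring A ketone 2-(benzyloxy)-1-{3-(benzyloxy)-6-[(tert-butyldimethylsilyl)oxy]-2,4-bis(methoxymethoxy)phenyl}ethan-1-one F1. Soft enolisation of this ketone (MgBr2·OEt2, iPr2NEt, CH2Cl2) and C-acylation with purchased 4-(benzyloxy)benzoyl chloride (O=C(Cl)c1ccc(OCc2ccccc2)cc1) would then give 14. In this variant C4 comes from 9, the bonds made are C4a–C4 and C3–C2, and neither CO nor palladium is involved.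

Step 4. Over-iodination to the di-iodide, or oxidation of the very electron-rich phenol by the iodinating agent, may erode the mono-iodide. Fallback, setting out from 5 and returning at 7: exhaustive iodination with NIS (2.2 equiv) to 4-(benzyloxy)-2,6-diiodo-3,5-bis(methoxymethoxy)phenol F2, then silylation (TBSOTf, 2,6-lutidine, CH2Cl2) to tert-butyl[4-(benzyloxy)-2,6-diiodo-3,5-bis(methoxymethoxy)phenoxy]dimethylsilane F3. A single iodine–magnesium exchange (iPrMgCl·LiCl, 1.0 equiv, THF, −40 °C) and protonation with methanol would give 7. The arylmagnesium formed by the first exchange is too electron-rich to exchange again, so selectivity no longer depends on stopping an electrophilic substitution halfway.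

Step 9. Two processes could interfere. Under fluoride the liberated phenoxide could trigger acyl transfer or retro-Claisen cleavage of the diketone. Under acid the C5 acetal could be lost before dehydration is complete, which would allow closure through the wrong oxygen. Fallback, setting out from 14 and returning at 17, with the three events separated and the dehydration done under base: 15 is isolated after the buffered fluoride step and dehydrated by mesylation and E1cB elimination of the beta-hydroxy ketone (MsCl, Et3N, CH2Cl2, 0 °C) to 16, which is isolated. Only then are the acetals removed with methanolic HCl to give 17. This fallback makes no compound outside the compound list (entry F0).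

Step 11. Loss of the sulfate by solvolysis if the medium turns acidic, stalling of the catalyst on a poorly soluble ionic substrate, or partial reduction of ring C may occur. Fallback, setting out from 17 and returning at 19, replacing steps 10 and 11: 17 is treated with 2,2,2-trichloroethyl chlorosulfate (ClS(=O)(=O)OCC(Cl)(Cl)Cl), Et3N and DMAP in THF to give the neutral, chromatographable diester 3,6-bis(benzyloxy)-2-[4-(benzyloxy)phenyl]-5-hydroxy-4-oxo-4H-chromen-7-yl 2,2,2-trichloroethyl sulfate F4. Transfer hydrogenolysis (Pd/C, HCO2NH4, MeOH, rt → 40 °C) should then remove the trichloroethyl group and the three benzyl ethers together in a buffered medium, giving 19 as its ammonium salt.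

## Further compounds

F1 | step 8 | 2-(benzyloxy)-1-{3-(benzyloxy)-6-[(tert-butyldimethylsilyl)oxy]-2,4-bis(methoxymethoxy)phenyl}ethan-1-one | CC(C)(C)[Si](C)(C)Oc1cc(OCOC)c(OCc2ccccc2)c(OCOC)c1C(=O)COCc1ccccc1
F2 | step 4 | 4-(benzyloxy)-2,6-diiodo-3,5-bis(methoxymethoxy)phenol | Oc1c(I)c(OCOC)c(OCc2ccccc2)c(OCOC)c1I
F3 | step 4 | tert-butyl[4-(benzyloxy)-2,6-diiodo-3,5-bis(methoxymethoxy)phenoxy]dimethylsilane | CC(C)(C)[Si](C)(C)Oc1c(I)c(OCOC)c(OCc2ccccc2)c(OCOC)c1I
F0 | step 9 | none | none
F4 | step 11 | 3,6-bis(benzyloxy)-2-[4-(benzyloxy)phenyl]-5-hydroxy-4-oxo-4H-chromen-7-yl 2,2,2-trichloroethyl sulfate | O=c1c(OCc2ccccc2)c(-c2ccc(OCc3ccccc3)cc2)oc2cc(OS(=O)(=O)OCC(Cl)(Cl)Cl)c(OCc3ccccc3)c(O)c12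
A1 | alternative 1 | 2-{(2E)-3-[4-(benzyloxy)phenyl]prop-2-en-1-yl}-3,5-bis(prop-2-en-1-yloxy)benzene-1,4-diol | Oc1cc(OCC=C)c(O)c(OCC=C)c1C/C=C/c1ccc(OCc2ccccc2)cc1
A2 | alternative 1 | 2-[4-(benzyloxy)phenyl]-5,7-bis(prop-2-en-1-yloxy)-2H-chromen-6-ol (racemic) | C=CCOc1cc2OC(c3ccc(OCc4ccccc4)cc3)C=Cc2c(OCC=C)c1O
A3 | alternative 2 | 3-[4-(benzyloxy)phenyl]prop-2-ynal | O=CC#Cc1ccc(OCc2ccccc2)cc1
A4 | alternative 2 | (2Z)-3-[4-(benzyloxy)-3,5-bis(methoxymethoxy)phenoxy]-3-[4-(benzyloxy)phenyl]prop-2-enal | O=C/C=C(\Oc1cc(OCOC)c(OCc2ccccc2)c(OCOC)c1)c1ccc(OCc2ccccc2)cc1
A5 | alternative 2 | 6-(benzyloxy)-2-[4-(benzyloxy)phenyl]-5,7-bis(methoxymethoxy)-4H-chromen-4-one | O=c1cc(-c2ccc(OCc3ccccc3)cc2)oc2cc(OCOC)c(OCc3ccccc3)c(OCOC)c12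
A6 | alternative 3 | 3-(benzyloxy)-6-{1-[4-(benzyloxy)phenyl]-2-oxoethoxy}-2,4-bis(methoxymethoxy)benzaldehyde (racemic) | O=CC(Oc1cc(OCOC)c(OCc2ccccc2)c(OCOC)c1C=O)c1ccc(OCc2ccccc2)cc1
A7 | alternative 3 | 6-(benzyloxy)-2-[4-(benzyloxy)phenyl]-3-hydroxy-5,7-bis(methoxymethoxy)-2,3-dihydro-4H-chromen-4-one (racemic, mixture of diastereomers) | O=C1C(O)C(c2ccc(OCc3ccccc3)cc2)Oc2cc(OCOC)c(OCc3ccccc3)c(OCOC)c12
A8 | alternative 3 | 6-(benzyloxy)-2-[4-(benzyloxy)phenyl]-4-hydroxy-5,7-bis(methoxymethoxy)-2H-chromen-3(4H)-one (racemic, mixture of diastereomers) | O=C1C(c2ccc(OCc3ccccc3)cc2)Oc2cc(OCOC)c(OCc3ccccc3)c(OCOC)c2C1O
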